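- I decide to read the flasks on the clock of the dusk run, since that run shows target still on its way up.

| setting | dusk | spring | west | south-east | south |
|---|---|---|---|---|---|
| substrate | 0.42 M | 0.66 M | 0.30 M | 0.30 M | 0.30 M |
| temperature | 65 °C | 98 °C | 50 °C | 80 °C | 110 °C |
| remark | run made earlier | run made earlier |  |  |  |
| time |  |  | 15 d | 15 d | 15 d |

- the best flask by amount of target, in percent of the substrate charged; "all alike" if 1.5 percentage points covers them all (west / south-east / south / all alike)
- amount of target at the end, in percent of the substrate charged, west
- amount of target at the end, in percent of the substrate charged, south-east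
- amount of target at the end, in percent of the substrate charged, south

- dusk (time / d: target / %, substrate / %): 1.25: 4.8, 8.2; 3.00: 17.8, 1.9; 5.00: 30.4, 2.1; 6.00: 33.2, 2.4
- spring (time / h: target / %, substrate / %): 2.50: 11.2, 5.1; 4.00: 13.8, 4.1; 12.0: 13.5, 2.3; 25.0: 14.8, 3.6

(readings scatter by 0.5 percentage points)

- the numbers in the tables scatter by 0.5 percentage points (one standard deviation)
- steps under discussion: substrate <-> intermediate A; substrate <-> intermediate B; intermediate A <-> target; intermediate A <-> intermediate B; target -> over-reaction product

- In dusk the rise of target slows between 3.00 d and 6.00 d, and dividing the earlier rate by the later gives, as a reading, a relaxation time of 1.85 d.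
- Spring's readings from 4.00 h on average a plateau of 14.0%, and the reading at 2.50 h has covered 79.8% of it, which gives a relaxation time of 1.56 h, so the clock runs 28.4 times faster in spring; spring differs from dusk in charge as well as temperature, but I assume that the temperature sets the clock, which gives as a reading an activation energy of 106 kJ mol⁻¹.
- One extreme flask is dusk replayed slowly, its target read off the dusk curve (kinetic control); the other stands on its plateau (thermodynamic control), and I expect a real flask at the lower of the two.
- West's 15 d are worth 2.61 d of dusk, and this count of dusk-days, a flask's time multiplied by its speed-up over dusk, is what I carry.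
- That falls between dusk's first two readings, so a straight line gives me 14.9% for west, on the high side, since dusk's rise is steeper after 1.25 d than before it.
- South-east has 74.2 d and south 1250 d, both far beyond 1.85 d, so I place them on plateaus: south-east near 21.6%, the geometric mean of dusk's last reading and spring's plateau, and south under 14.0%, which puts south-east ahead in my reckoning.
- The forecast names south-east, with west 22% (11% to 38%), south-east 27% (20% to 35%) and south 10% (4% to 14%), holding that “west stays kinetically limited”; my west is lower.
- The flasks give west 11.0%, south-east 29.8% and south 7.33%, so south-east leads.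

    substrate ⇌ intermediate A (K = 37.0, k = 8.10 × 10⁻⁶ s⁻¹, Ea = 110 kJ mol⁻¹, ΔH = −33.0 kJ mol⁻¹)
    substrate ⇌ intermediate B (K = 11.0, k = 1.30 × 10⁻⁴ s⁻¹, Ea = 110 kJ mol⁻¹, ΔH = −53.0 kJ mol⁻¹)
    intermediate A ⇌ target (K = 0.570, k = 3.40 × 10⁻⁵ s⁻¹, Ea = 110 kJ mol⁻¹, ΔH = −63.0 kJ mol⁻¹)
    intermediate A ⇌ intermediate B (k = 6.60 × 10⁻⁶ s⁻¹, Ea = 124 kJ mol⁻¹)
    target → over-reaction product (k = 2.80 × 10⁻⁸ s⁻¹, Ea = 122 kJ mol⁻¹)
    (constants at 80 °C)

- West's 2.61 d of dusk-days compare with the reading of 1.85 d, and its 11.0% lies between dusk's readings of 4.8% and 17.8%, far below the 68.4% it reaches after 150 d. A neighbour flask, south kept at 85 °C, has 123 d of dusk-days, far beyond 1.85 d, and it ends with target at 24.1%.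

(The runs come from a simulation for substances that don't exist; the scatter is artificial.)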